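Isoflavan numbering is used: O1, C2, C3, C4, C4a, C5–C8, C8a for rings C and A, primed numbers for ring B.

**Plan**
- **Cuts:** The silyl group on O2' comes off last. Ring C is then cut twice at once, at O1–C2 and at C4–C4a. This leaves 2,6-dihydroxy-4-methoxybenzaldehyde (all of ring A, CHO included) and a 2-arylacrolein (ring B plus C2–C3–C4). The enal goes back through C4 (methylenation) and C2 (Wittig homologation) to a benzaldehyde, and the prenyl group goes back through a Claisen shift to O2'.
- **Enabling feature:** Ring A is a symmetric formylphloroglucinol monomethyl ether in disguise. Its two OH/ortho-CH pairs (O1/C4a and O7/C6) are equivalent, and C8 between the hydroxyls is blocked by CHO. C3 lies between two CH2 groups. A phenol O/ortho-C 1,3-dinucleophile and an enal 1,3-dielectrophile therefore fit together with no regiochemical choice.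
- **Forward order:** Ring B is dressed first (O-tert-prenylation, Claisen shift to C3', silylation, homologation, methylenation). The ring A partner takes one step. Ring C arises last, in a reductive [3+3] annulation that joins the halves, closes the ring, adjusts the oxidation level and sets C3.
- **Stereochemistry:** C3 (R) is the only stereocentre. A chiral Brønsted acid sets it in the annulation. The C3-epimeric oxocarbenium ions equilibrate through an achiral 4H-chromene, and one ion pair is reduced faster by a Hantzsch ester.

Key step: step 8

The catalyst enantiomer that gives the 3R product is chosen by trial. The sense of induction is to be checked in the first run.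

Step 1
Reactants: 1 2-methylbut-3-en-2-ol
Product: 3 isobutyl 2-methylbut-3-en-2-yl carbonate, via lithium 2-methylbut-3-en-2-olate 2 (not isolated)
Conditions: n-BuLi, THF, −78 °C; then i-BuOCOCl, −78 °C → rt
Reagents that add atoms: isobutyl chloroformate, CC(C)COC(=O)Cl
Why: Acylation of a pre-formed tertiary lithium alkoxide with a chloroformate is the standard carbonate synthesis and should outrun any ionisation of the tertiary allylic system because the medium stays basic and cold.

Step 2
Reactants: 3 isobutyl 2-methylbut-3-en-2-yl carbonate, 4 2-hydroxy-4-methoxybenzaldehyde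
Product: 5 4-methoxy-2-[(2-methylbut-3-en-2-yl)oxy]benzaldehyde
Conditions: Pd(PPh3)4 (5 mol %), THF, 0 °C
Reagents that add atoms: none
Why: Tsuji–Trost O-allylation: zerovalent palladium ionises carbonate 3 with loss of CO2, the isobutoxide set free deprotonates phenol 4, and at 0 °C the phenoxide should attack the more substituted allyl terminus to give the kinetic tertiary ether.

Step 3
Reactants: 5 4-methoxy-2-[(2-methylbut-3-en-2-yl)oxy]benzaldehyde
Product: 6 2-hydroxy-4-methoxy-3-(3-methylbut-2-en-1-yl)benzaldehyde
Conditions: PhMe, 120 °C, sealed tube
Reagents that add atoms: none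
Why: Aromatic Claisen rearrangement: the [3,3] shift turns the 1,1-dimethylallyl ether end for end into a linear prenyl group and can end productively only at C3, the one ortho position that carries a hydrogen for rearomatisation.

Step 4
Reactants: 6 2-hydroxy-4-methoxy-3-(3-methylbut-2-en-1-yl)benzaldehyde
Product: 7 2-[(tert-butyldimethylsilyl)oxy]-4-methoxy-3-(3-methylbut-2-en-1-yl)benzaldehyde
Conditions: TBSCl, imidazole, DMF, 40 °C
Reagents that add atoms: TBSCl, CC(C)(C)[Si](C)(C)Cl
Why: Standard phenol silylation, which masks O2' so that it cannot add to the enal or to C2 later on, with a group that should withstand the ylide, dilute acid, the amine catalyst and the Brønsted acid of step 8 and that leaves with fluoride.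

Step 5
Reactants: 7 2-[(tert-butyldimethylsilyl)oxy]-4-methoxy-3-(3-methylbut-2-en-1-yl)benzaldehyde
Product: 9 2-{2-[(tert-butyldimethylsilyl)oxy]-4-methoxy-3-(3-methylbut-2-en-1-yl)phenyl}acetaldehyde, via methyl enol ether 8 (not isolated)
Conditions: Ph3P(CH2OMe)Cl, KN(SiMe3)2, THF, −78 → 0 °C; then 1 M aq HCl, THF, rt
Reagents that add atoms: (methoxymethyl)triphenylphosphonium chloride, COC[P+](c1ccccc1)(c1ccccc1)c1ccccc1.[Cl-]; water, O
Why: Wittig methoxymethylenation and acid hydrolysis of the enol ether, the classical one-carbon homologation of an aryl aldehyde, in which the aryl silyl ether and the trisubstituted alkene should tolerate dilute acid at room temperature.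

Step 6
Reactants: 9 2-{2-[(tert-butyldimethylsilyl)oxy]-4-methoxy-3-(3-methylbut-2-en-1-yl)phenyl}acetaldehyde
Product: 10 2-{2-[(tert-butyldimethylsilyl)oxy]-4-methoxy-3-(3-methylbut-2-en-1-yl)phenyl}prop-2-enal
Conditions: 37% aq CH2O, pyrrolidine (10 mol %), EtCO2H (10 mol %), i-PrOH, 45 °C
Reagents that add atoms: formaldehyde, C=O
Why: Aminocatalytic α-methylenation (Mannich condensation with formaldehyde through the enamine, then β-elimination of the amine), a known reaction of arylacetaldehydes, which installs C4 as the free CH2 terminus of the enal; 10 is used without storage.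

Step 7
Reactants: 11 2,4,6-trihydroxybenzaldehyde
Product: 12 2,6-dihydroxy-4-methoxybenzaldehyde
Conditions: Me2SO4 (1.0 equiv), K2CO3 (1.0 equiv), acetone, rt
Reagents that add atoms: dimethyl sulfate, COS(=O)(=O)OC
Why: Williamson-type O-methylation under stoichiometric control: the 4-OH para to the formyl group is the most acidic and the least hindered hydroxyl, the two ortho hydroxyls are tied up in hydrogen bonding to C=O, and the hard electrophile favours O- over C-methylation.

Step 8
Reactants: 10 2-{2-[(tert-butyldimethylsilyl)oxy]-4-methoxy-3-(3-methylbut-2-en-1-yl)phenyl}prop-2-enal, 12 2,6-dihydroxy-4-methoxybenzaldehyde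
Product: 16 (3R)-3-{2-[(tert-butyldimethylsilyl)oxy]-4-methoxy-3-(3-methylbut-2-en-1-yl)phenyl}-7-hydroxy-5-methoxy-3,4-dihydro-2H-chromene-8-carbaldehyde, via chroman-2-ol lactol 13 (not isolated), via 3-aryl-4H-chromene 14 (not isolated), via chroman oxocarbenium ion 15 (not isolated)
Conditions: 3,3'-bis(2,4,6-triisopropylphenyl)-1,1'-binaphthyl-2,2'-diyl N-(trifluoromethylsulfonyl)phosphoramide (10 mol %, enantiomer chosen for the 3R configuration of 16), 12 (2 equiv), CH2Cl2–PhMe, 0 °C → rt, 10 added by syringe pump; then, same flask, 5 Å MS, Hantzsch ester (diethyl 2,6-dimethyl-1,4-dihydropyridine-3,5-dicarboxylate, 1.4 equiv), 40 °C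
Reagents that add atoms: none
Why: Proposed new method: the phosphoramide holds the enal C=O of 10 by its acidic N–H and a phenol O–H of 12 by its P=O, the ring CH next to that OH adds to the unsubstituted β-CH2 (C4–C4a bond), the aldehyde thus unmasked is captured at once by the same OH (O1–C2 bond) to give lactol 13, and, once sieves and Hantzsch ester are added, 13 loses water to 4H-chromene 14, 14 is protonated at C3 to oxocarbenium ion 15 paired with the chiral anion, and 15 takes hydride at C2. The closest known reaction types are the organocatalytic Friedel–Crafts/hemiacetalisation [3+3] annulation of naphthols and electron-rich phenols with enals to chroman-2-ols, the chiral phosphoric acid/Hantzsch ester reductive amination of racemising α-aryl aldehydes (dynamic kinetic resolution), the transfer hydrogenation of 3-substituted quinolines by way of enantioselective protonation and the chiral-anion-paired reduction of benzopyrylium ions, and the new element is their merger, with an O-aryl oxocarbenium ion as the hydride acceptor. Ring C closes in the 6-exo-trig mode, phenol oxygen onto the formyl carbon. C3 is the only new stereocentre and is controlled by the chiral phosphoramidate: the two enantiomers of 15 interconvert through achiral 14, the anion biases the face of protonation and the matched ion pair should be reduced faster (Curtin–Hammett situation), and in 16 C3 has lost its acidifying neighbour and can no longer racemise. Site selectivity needs no control, since the two OH/CH pairs of 12 are equivalent by symmetry, the carbon between the hydroxyls is blocked by CHO and the free β-CH2 of 10 favours 1,4- over 1,2-attack, while a second annulation at O7/C6 is held back by the excess of 12 and the slow addition of 10. Chemoselectivity is secured by the order of addition and by the substrate: the Hantzsch ester meets no enal, it is by far the better nucleophile than phenol 12 for cation 15, the chelated aryl CHO (a vinylogous acid) and the prenyl alkene should not be activated by an acid of this strength, and the silyl ether keeps O2' from adding to the enal or to C2.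

Step 9
Reactants: 16 (3R)-3-{2-[(tert-butyldimethylsilyl)oxy]-4-methoxy-3-(3-methylbut-2-en-1-yl)phenyl}-7-hydroxy-5-methoxy-3,4-dihydro-2H-chromene-8-carbaldehyde
Product: 17 (3R)-7-hydroxy-3-[2-hydroxy-4-methoxy-3-(3-methylbut-2-en-1-yl)phenyl]-5-methoxy-3,4-dihydro-2H-chromene-8-carbaldehyde (CNP0321751.1)
Conditions: Bu4NF, AcOH, THF, 0 °C
Reagents that add atoms: none
Why: Fluoride-induced cleavage of an aryl silyl ether, buffered with acetic acid so that the phenoxides and the aldehyde stay quiet, which cannot touch C3 because this centre bears no acidic hydrogen.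

**Compound list**
1 | 2-methylbut-3-en-2-ol | CC(C)(O)C=C | starting material
2 | lithium 2-methylbut-3-en-2-olate | [Li+].[O-]C(C)(C)C=C | intermediate
3 | isobutyl 2-methylbut-3-en-2-yl carbonate | CC(C)COC(=O)OC(C)(C)C=C | intermediate
4 | 2-hydroxy-4-methoxybenzaldehyde | COc1ccc(C=O)c(O)c1 | starting material
5 | 4-methoxy-2-[(2-methylbut-3-en-2-yl)oxy]benzaldehyde | COc1ccc(C=O)c(OC(C)(C)C=C)c1 | intermediate
6 | 2-hydroxy-4-methoxy-3-(3-methylbut-2-en-1-yl)benzaldehyde | COc1ccc(C=O)c(O)c1CC=C(C)C | intermediate
7 | 2-[(tert-butyldimethylsilyl)oxy]-4-methoxy-3-(3-methylbut-2-en-1-yl)benzaldehyde | COc1ccc(C=O)c(O[Si](C)(C)C(C)(C)C)c1CC=C(C)C | intermediate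
8 | tert-butyl[3-methoxy-6-(2-methoxyethenyl)-2-(3-methylbut-2-en-1-yl)phenoxy]dimethylsilane (E/Z mixture) | COC=Cc1ccc(OC)c(CC=C(C)C)c1O[Si](C)(C)C(C)(C)C | intermediate
9 | 2-{2-[(tert-butyldimethylsilyl)oxy]-4-methoxy-3-(3-methylbut-2-en-1-yl)phenyl}acetaldehyde | COc1ccc(CC=O)c(O[Si](C)(C)C(C)(C)C)c1CC=C(C)C | intermediate
10 | 2-{2-[(tert-butyldimethylsilyl)oxy]-4-methoxy-3-(3-methylbut-2-en-1-yl)phenyl}prop-2-enal | COc1ccc(C(=C)C=O)c(O[Si](C)(C)C(C)(C)C)c1CC=C(C)C | intermediate
11 | 2,4,6-trihydroxybenzaldehyde | O=Cc1c(O)cc(O)cc1O | starting material
12 | 2,6-dihydroxy-4-methoxybenzaldehyde | COc1cc(O)c(C=O)c(O)c1 | intermediate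
13 | 3-{2-[(tert-butyldimethylsilyl)oxy]-4-methoxy-3-(3-methylbut-2-en-1-yl)phenyl}-2,7-dihydroxy-5-methoxy-3,4-dihydro-2H-chromene-8-carbaldehyde (lactol, mixture of stereoisomers) | COc1ccc(C2Cc3c(OC)cc(O)c(C=O)c3OC2O)c(O[Si](C)(C)C(C)(C)C)c1CC=C(C)C | intermediate
14 | 3-{2-[(tert-butyldimethylsilyl)oxy]-4-methoxy-3-(3-methylbut-2-en-1-yl)phenyl}-7-hydroxy-5-methoxy-4H-chromene-8-carbaldehyde | COc1ccc(C2=COc3c(C=O)c(O)cc(OC)c3C2)c(O[Si](C)(C)C(C)(C)C)c1CC=C(C)C | intermediate
15 | (3R)-3-{2-[(tert-butyldimethylsilyl)oxy]-4-methoxy-3-(3-methylbut-2-en-1-yl)phenyl}-8-formyl-7-hydroxy-5-methoxy-3,4-dihydrochromen-1-ium (cation of the ion pair with the catalyst anion) | COc1ccc([C@@H]2C=[O+]c3c(C=O)c(O)cc(OC)c3C2)c(O[Si](C)(C)C(C)(C)C)c1CC=C(C)C | intermediate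
16 | (3R)-3-{2-[(tert-butyldimethylsilyl)oxy]-4-methoxy-3-(3-methylbut-2-en-1-yl)phenyl}-7-hydroxy-5-methoxy-3,4-dihydro-2H-chromene-8-carbaldehyde | COc1ccc([C@@H]2COc3c(C=O)c(O)cc(OC)c3C2)c(O[Si](C)(C)C(C)(C)C)c1CC=C(C)C | intermediate
17 | (3R)-7-hydroxy-3-[2-hydroxy-4-methoxy-3-(3-methylbut-2-en-1-yl)phenyl]-5-methoxy-3,4-dihydro-2H-chromene-8-carbaldehyde | COc1ccc([C@@H]2COc3c(C=O)c(O)cc(OC)c3C2)c(O)c1CC=C(C)C | target

Total step count: 9. Longest linear sequence: 8 steps (1 to 17 through steps 1–6, 8 and 9). Step 7 is a one-step side branch.

**Steps most likely to fail**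

1. **Step 8 (proposed new method).**
   - What may go wrong:
     - slow Friedel–Crafts addition of the formyl-deactivated phenol
     - stalling at the lactol or 4H-chromene stage because ionisation to an O-aryl oxocarbenium ion is slow
     - capture of the cation by a second molecule of phenol before the hydride donor is present
     - a second annulation on ring A
     - poor discrimination between the two ion pairs
   - The fallback uses known reaction types only. It sets out from 10 and 12 and comes back to the route at 16.
   - The union is run through the phenolate of 12 (Et3N cat., MeCN, rt). Michael addition through carbon and then hemiacetalisation follow, and the reaction is stopped at racemic lactol 13, which is now isolated.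
   - An NADPH-dependent ketoreductase (alcohol dehydrogenase class) then reduces the open hydroxy aldehyde form of 13. It is run with glucose/glucose dehydrogenase recycling in phosphate buffer at pH 8 with DMSO as cosolvent.
   - The α-aryl centre racemises by enolisation during this reduction. This is a dynamic reductive kinetic resolution, as established for racemic 2-arylpropanals. The doubly ortho-substituted, chelated aryl CHO is not expected to be accepted by the enzyme.
   - This should give 3-[(2R)-2-{2-[(tert-butyldimethylsilyl)oxy]-4-methoxy-3-(3-methylbut-2-en-1-yl)phenyl}-3-hydroxypropyl]-2,6-dihydroxy-4-methoxybenzaldehyde F1.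
   - Mitsunobu etherification (PPh3, DIAD, THF, 0 °C) is the usual closure of ring C of isoflavans. It gives 16, since only the hydroxyl next to the side chain can reach the primary carbon.

2. **Step 6.**
   - What may go wrong:
     - self-condensation of the arylacetaldehyde
     - hetero-Diels–Alder dimerisation or polymerisation of the enal while it is formed, isolated or handled
   - The fallback sets out from 9 and 12 and comes back to the route at 13.
   - The methylenation (aq CH2O, pyrrolidine and EtCO2H as catalysts, i-PrOH, 45 °C) is run in the presence of 12. Enal 10 then stays at a low stationary concentration and is consumed by the phenol as it forms.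
   - Lactol 13 is isolated and enters step 8 at the point where catalyst, sieves and Hantzsch ester are added. No compound outside the list is made on this way (F0).

3. **Step 2.**
   - What may go wrong:
     - low reactivity of the chelated hydroxyl
     - re-ionisation of the tertiary ether by zerovalent palladium, with drift to the linear O-prenyl isomer, whose Claisen shift would deliver the wrong allyl terminus
   - The fallback sets out from 4 and comes back to the route at 5.
   - Copper-catalysed etherification with 3-chloro-3-methylbut-1-yne (CuCl2 cat., DBU, MeCN, 0 °C) should give 4-methoxy-2-[(2-methylbut-3-yn-2-yl)oxy]benzaldehyde F2.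
   - Semihydrogenation of the alkyne (H2, Pd/CaCO3 poisoned with Pb(OAc)2, quinoline, EtOAc) then gives 5 with no allyl-metal species that could scramble the ether.

Further compounds
F1 | step 8 | 3-[(2R)-2-{2-[(tert-butyldimethylsilyl)oxy]-4-methoxy-3-(3-methylbut-2-en-1-yl)phenyl}-3-hydroxypropyl]-2,6-dihydroxy-4-methoxybenzaldehyde | COc1ccc([C@H](CO)Cc2c(O)c(C=O)c(O)cc2OC)c(O[Si](C)(C)C(C)(C)C)c1CC=C(C)C
F0 | step 6 | none | none
F2 | step 2 | 4-methoxy-2-[(2-methylbut-3-yn-2-yl)oxy]benzaldehyde | COc1ccc(C=O)c(OC(C)(C)C#C)c1
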